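**Strategy.** Everything rests on forming the C4–C4a bond last. Ring C is closed by intramolecular Friedel–Crafts acylation of an open-chain 3-aryloxy-3-aryl-2-silyloxypropanoic acid in which both stereocentres (future C2 and C3) are already set. The step exploits the substitution of ring A: C8 carries the prenyl group, so C4a is the only unsubstituted carbon ortho to O1 that the O1–C2–C3 tether can reach, and the 6-prenyl isomer cannot arise. The precursor joins three fragments by an Evans syn glycolate aldol and a Mitsunobu etherification with inversion; its ring A phenols are MOM ethers and O3 is a TBS ether, so one acid treatment releases the target.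

Key step: step 8

Assumption: 2-(tert-butyldimethylsilyloxy)acetic acid (9) is taken as a catalogue compound; otherwise it follows from methyl glycolate by silylation and saponification.

Step 1
Reactants: 1 phloroglucinol (benzene-1,3,5-triol)
Product: 2 3,5-bis(methoxymethoxy)phenol
Conditions: MOMCl (2.0 equiv), i-Pr2NEt (2.2 equiv), THF, 0 °C to rt; chromatography
Reagents that add atoms: chloromethyl methyl ether (MOMCl), COCCl
Why: O-alkylation of the phenol with the hard electrophile MOMCl (acetal-type Williamson etherification) should give a statistical mixture in which every bis-ether is the same compound because the three hydroxyls of 1 are equivalent, so only mono- and tris-ethers have to be removed.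

Step 2
Reactants: 2 3,5-bis(methoxymethoxy)phenol; 3 prenyl bromide (1-bromo-3-methylbut-2-ene)
Product: 5 3,5-bis(methoxymethoxy)-2-(3-methylbut-2-en-1-yl)phenol, via sodium phenoxide 4 (not isolated)
Conditions: NaH (1.0 equiv), toluene, 0 °C; then 3 (0.9 equiv), 0 °C to rt
Reagents that add atoms: none
Why: Ortho C-alkylation of a sodium phenoxide in a non-polar solvent: the tight ion pair shields oxygen and delivers the allylic bromide to the ortho carbon through a cyclic array, the two ortho carbons of 2 are equivalent, and tautomerisation of the dienone restores the phenol.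

Step 3
Reactants: 6 3-bromo-4-methoxybenzaldehyde; 7 tributyl(3-methylbut-2-en-1-yl)stannane
Product: 8 4-methoxy-3-(3-methylbut-2-en-1-yl)benzaldehyde
Conditions: Pd(PPh3)4 (5 mol %), DMF, 90 °C
Reagents that add atoms: none
Why: Stille cross-coupling, in which zerovalent palladium inserts into the aryl C–Br bond, the prenyl group is transferred from tin and reductive elimination at the less hindered allyl terminus should give the linear prenyl arene while the aldehyde is untouched under neutral conditions.

Step 4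
Reactants: 9 2-(tert-butyldimethylsilyloxy)acetic acid; 10 (R)-4-benzyl-1,3-oxazolidin-2-one
Product: 12 (R)-4-benzyl-3-[2-(tert-butyldimethylsilyloxy)acetyl]-1,3-oxazolidin-2-one, via mixed pivalic anhydride 11 (not isolated)
Conditions: PivCl, Et3N, THF, −20 °C; then 10, LiCl, −20 °C to rt
Reagents that add atoms: none
Why: N-acylation of the oxazolidinone through a mixed pivalic anhydride (LiCl/Et3N variant of the Evans acylation), in which the hindered pivaloyl carbonyl directs attack to the glycolyl carbonyl; a silyl ether is chosen for the future O3 because it does not chelate the Lewis acid of step 8 and leaves with the MOM groups in step 9.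

Step 5
Reactants: 12 (R)-4-benzyl-3-[2-(tert-butyldimethylsilyloxy)acetyl]-1,3-oxazolidin-2-one; 8 4-methoxy-3-(3-methylbut-2-en-1-yl)benzaldehyde
Product: 14 (R)-4-benzyl-3-[(2R,3S)-2-(tert-butyldimethylsilyloxy)-3-hydroxy-3-[4-methoxy-3-(3-methylbut-2-en-1-yl)phenyl]propanoyl]-1,3-oxazolidin-2-one, via dibutylboron Z-enolate 13 (not isolated)
Conditions: n-Bu2BOTf (1.1 equiv), Et3N (1.3 equiv), CH2Cl2, −78 to 0 °C; then 8, −78 to 0 °C; pH 7 buffer, MeOH, H2O2, 0 °C
Reagents that add atoms: none
Why: Evans syn glycolate aldol, in which soft enolisation gives the Z boron enolate and the aldehyde adds through a Zimmerman–Traxler chair on the enolate face away from the benzyl group of the (R)-auxiliary, which should set the silyloxy carbon as R and the carbinol carbon as S (2,3-syn); the buffered peroxide work-up leaves the prenyl group alone.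

Step 6
Reactants: 14 (R)-4-benzyl-3-[(2R,3S)-2-(tert-butyldimethylsilyloxy)-3-hydroxy-3-[4-methoxy-3-(3-methylbut-2-en-1-yl)phenyl]propanoyl]-1,3-oxazolidin-2-one; 5 3,5-bis(methoxymethoxy)-2-(3-methylbut-2-en-1-yl)phenol
Product: 15 (R)-4-benzyl-3-[(2R,3R)-3-[3,5-bis(methoxymethoxy)-2-(3-methylbut-2-en-1-yl)phenoxy]-2-(tert-butyldimethylsilyloxy)-3-[4-methoxy-3-(3-methylbut-2-en-1-yl)phenyl]propanoyl]-1,3-oxazolidin-2-one
Conditions: PPh3, DIAD, toluene, 0 °C to rt
Reagents that add atoms: none
Why: Mitsunobu etherification, in which the benzylic hydroxyl is activated as an alkoxyphosphonium ion and displaced by the phenoxide of 5 in an SN2 step with inversion, turning the S carbinol into the R aryl ether and the syn adduct into the anti arrangement that becomes 2,3-trans in ring C.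

Step 7
Reactants: 15 (R)-4-benzyl-3-[(2R,3R)-3-[3,5-bis(methoxymethoxy)-2-(3-methylbut-2-en-1-yl)phenoxy]-2-(tert-butyldimethylsilyloxy)-3-[4-methoxy-3-(3-methylbut-2-en-1-yl)phenyl]propanoyl]-1,3-oxazolidin-2-one
Product: 17 (2R,3R)-3-[3,5-bis(methoxymethoxy)-2-(3-methylbut-2-en-1-yl)phenoxy]-2-(tert-butyldimethylsilyloxy)-3-[4-methoxy-3-(3-methylbut-2-en-1-yl)phenyl]propanoic acid, via lithium percarboxylate 16 (not isolated)
Conditions: LiOH, H2O2, THF/H2O, 0 °C; then aqueous Na2SO3; cold dilute HCl to pH 4
Reagents that add atoms: hydrogen peroxide (as LiOOH; supplies the carboxyl OH oxygen), OO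
Why: Evans auxiliary hydrolysis with LiOOH, whose nucleophilic but weakly basic anion attacks the exocyclic imide carbonyl at 0 °C so that neither the silyloxy-bearing centre nor the beta-aryloxy group should be disturbed, and whose percarboxylate product is not an epoxidising species and is reduced by sulfite before acidification.

Step 8
Reactants: 17 (2R,3R)-3-[3,5-bis(methoxymethoxy)-2-(3-methylbut-2-en-1-yl)phenoxy]-2-(tert-butyldimethylsilyloxy)-3-[4-methoxy-3-(3-methylbut-2-en-1-yl)phenyl]propanoic acid
Product: 19 (2R,3R)-3-(tert-butyldimethylsilyloxy)-5,7-bis(methoxymethoxy)-2-[4-methoxy-3-(3-methylbut-2-en-1-yl)phenyl]-8-(3-methylbut-2-en-1-yl)chroman-4-one, via acid chloride 18 (not isolated)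
Conditions: 1-chloro-N,N,2-trimethylprop-1-en-1-amine (1.2 equiv), CH2Cl2, 0 °C; then 2,6-di-tert-butyl-4-methylpyridine (1.5 equiv), SnCl4 (2.5 equiv), −78 to −40 °C; cold aqueous NaHCO3 quench
Reagents that add atoms: none
Why: Intramolecular Friedel–Crafts acylation, the established route from 3-aryloxypropanoic acids to chroman-4-ones: the chloroenamine turns the acid into acid chloride 18 without liberating HCl, SnCl4 polarises the C–Cl bond to an acylium-type complex, C4a of ring A attacks it and the hindered pyridine takes the proton from the sigma complex. Ring C closes in a six-membered mode in which the attacking C4a=C8a bond of the arene lies inside the new ring and the acyl C=O outside it. No stereocentre is formed; C2 and C3 were set in the open chain and take no part in bond making, and the neutral, cold activation is meant to avoid ketene formation or enolisation at the silyloxy-bearing carbon. Regioselectivity among the ring A carbons is secured by the substrate: the O1–C2–C3 tether reaches only the two carbons ortho to O1, C8 is blocked by its prenyl group and C6 is out of reach, while C4a is ortho to O1 and the C5 oxygen and para to the C7 oxygen. Ring B does not compete because its open positions are meta to the methoxy group and attack there would need a five-membered ring. The proton trap and the low temperature are there to keep the two prenyl groups, the MOM acetals and the benzylic aryl ether intact.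

Step 9
Reactants: 19 (2R,3R)-3-(tert-butyldimethylsilyloxy)-5,7-bis(methoxymethoxy)-2-[4-methoxy-3-(3-methylbut-2-en-1-yl)phenyl]-8-(3-methylbut-2-en-1-yl)chroman-4-one
Product: 20 (2R,3R)-3,5,7-trihydroxy-2-[4-methoxy-3-(3-methylbut-2-en-1-yl)phenyl]-8-(3-methylbut-2-en-1-yl)chroman-4-one (target)
Conditions: HCl in MeOH (1.25 M), 0 °C to rt
Reagents that add atoms: none
Why: Acid-catalysed acetal exchange of the two MOM ethers and acid-catalysed methanolysis of the silyl ether in one operation, run at mild temperature so that the prenyl groups should not be protonated and the thermodynamically preferred 2,3-trans ring is kept.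

**Compound list**

1 | phloroglucinol (benzene-1,3,5-triol) | Oc1cc(O)cc(O)c1 | starting material
2 | 3,5-bis(methoxymethoxy)phenol | COCOc1cc(O)cc(OCOC)c1 | intermediate
3 | prenyl bromide (1-bromo-3-methylbut-2-ene) | CC(C)=CCBr | starting material
4 | sodium 3,5-bis(methoxymethoxy)phenoxide | COCOc1cc([O-])cc(OCOC)c1.[Na+] | intermediate (not isolated)
5 | 3,5-bis(methoxymethoxy)-2-(3-methylbut-2-en-1-yl)phenol | COCOc1cc(O)c(CC=C(C)C)c(OCOC)c1 | intermediate
6 | 3-bromo-4-methoxybenzaldehyde | COc1ccc(C=O)cc1Br | starting material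
7 | tributyl(3-methylbut-2-en-1-yl)stannane | CCCC[Sn](CCCC)(CCCC)CC=C(C)C | starting material
8 | 4-methoxy-3-(3-methylbut-2-en-1-yl)benzaldehyde | COc1ccc(C=O)cc1CC=C(C)C | intermediate
9 | 2-(tert-butyldimethylsilyloxy)acetic acid | CC(C)(C)[Si](C)(C)OCC(=O)O | starting material
10 | (R)-4-benzyl-1,3-oxazolidin-2-one | O=C1N[C@H](Cc2ccccc2)CO1 | starting material
11 | 2-(tert-butyldimethylsilyloxy)acetic pivalic anhydride | CC(C)(C)C(=O)OC(=O)CO[Si](C)(C)C(C)(C)C | intermediate (not isolated)
12 | (R)-4-benzyl-3-[2-(tert-butyldimethylsilyloxy)acetyl]-1,3-oxazolidin-2-one | CC(C)(C)[Si](C)(C)OCC(=O)N1[C@H](Cc2ccccc2)COC1=O | intermediate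
13 | dibutylboron Z-enolate of 12 | CCCCB(CCCC)O/C(=C\O[Si](C)(C)C(C)(C)C)N1[C@H](Cc2ccccc2)COC1=O | intermediate (not isolated)
14 | (R)-4-benzyl-3-[(2R,3S)-2-(tert-butyldimethylsilyloxy)-3-hydroxy-3-[4-methoxy-3-(3-methylbut-2-en-1-yl)phenyl]propanoyl]-1,3-oxazolidin-2-one | COc1ccc([C@H](O)[C@@H](O[Si](C)(C)C(C)(C)C)C(=O)N2[C@H](Cc3ccccc3)COC2=O)cc1CC=C(C)C | intermediate
15 | (R)-4-benzyl-3-[(2R,3R)-3-[3,5-bis(methoxymethoxy)-2-(3-methylbut-2-en-1-yl)phenoxy]-2-(tert-butyldimethylsilyloxy)-3-[4-methoxy-3-(3-methylbut-2-en-1-yl)phenyl]propanoyl]-1,3-oxazolidin-2-one | COc1ccc([C@@H](Oc2cc(OCOC)cc(OCOC)c2CC=C(C)C)[C@@H](O[Si](C)(C)C(C)(C)C)C(=O)N3[C@H](Cc4ccccc4)COC3=O)cc1CC=C(C)C | intermediate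
16 | lithium (2R,3R)-3-[3,5-bis(methoxymethoxy)-2-(3-methylbut-2-en-1-yl)phenoxy]-2-(tert-butyldimethylsilyloxy)-3-[4-methoxy-3-(3-methylbut-2-en-1-yl)phenyl]propaneperoxoate | COc1ccc([C@@H](Oc2cc(OCOC)cc(OCOC)c2CC=C(C)C)[C@@H](O[Si](C)(C)C(C)(C)C)C(=O)O[O-])cc1CC=C(C)C.[Li+] | intermediate (not isolated)
17 | (2R,3R)-3-[3,5-bis(methoxymethoxy)-2-(3-methylbut-2-en-1-yl)phenoxy]-2-(tert-butyldimethylsilyloxy)-3-[4-methoxy-3-(3-methylbut-2-en-1-yl)phenyl]propanoic acid | COc1ccc([C@@H](Oc2cc(OCOC)cc(OCOC)c2CC=C(C)C)[C@@H](O[Si](C)(C)C(C)(C)C)C(=O)O)cc1CC=C(C)C | intermediate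
18 | (2R,3R)-3-[3,5-bis(methoxymethoxy)-2-(3-methylbut-2-en-1-yl)phenoxy]-2-(tert-butyldimethylsilyloxy)-3-[4-methoxy-3-(3-methylbut-2-en-1-yl)phenyl]propanoyl chloride | COc1ccc([C@@H](Oc2cc(OCOC)cc(OCOC)c2CC=C(C)C)[C@@H](O[Si](C)(C)C(C)(C)C)C(Cl)=O)cc1CC=C(C)C | intermediate (not isolated)
19 | (2R,3R)-3-(tert-butyldimethylsilyloxy)-5,7-bis(methoxymethoxy)-2-[4-methoxy-3-(3-methylbut-2-en-1-yl)phenyl]-8-(3-methylbut-2-en-1-yl)chroman-4-one | COc1ccc([C@H]2Oc3c(CC=C(C)C)c(OCOC)cc(OCOC)c3C(=O)[C@@H]2O[Si](C)(C)C(C)(C)C)cc1CC=C(C)C | intermediate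
20 | (2R,3R)-3,5,7-trihydroxy-2-[4-methoxy-3-(3-methylbut-2-en-1-yl)phenyl]-8-(3-methylbut-2-en-1-yl)chroman-4-one | COc1ccc([C@H]2Oc3c(CC=C(C)C)c(O)cc(O)c3C(=O)[C@@H]2O)cc1CC=C(C)C | target

**Total step count:** 9 steps.
**Longest linear sequence:** 6 steps (steps 1, 2, 6, 7, 8, 9; the branches through steps 4, 5 and through steps 3, 5 are equally long).

**Three steps most likely to fail**

Step 8 (ring closure). The Lewis acid may ionise the electron-rich benzylic aryl ether, strip the MOM acetals or allow protonation of a prenyl group faster than the acyl chloride closes ring C. The fallback forms the same C4–C4a bond at the aldehyde oxidation level, where a weaker, proton-scavenging Lewis acid suffices. It sets out from 15: LiBH4 (THF, MeOH, 0 °C) cleaves the auxiliary reductively to (2S,3R)-3-[3,5-bis(methoxymethoxy)-2-(3-methylbut-2-en-1-yl)phenoxy]-2-(tert-butyldimethylsilyloxy)-3-[4-methoxy-3-(3-methylbut-2-en-1-yl)phenyl]propan-1-ol F1. Dess–Martin periodinane (NaHCO3, CH2Cl2) gives the corresponding (2R,3R)-propanal F2. Me2AlCl (CH2Cl2, −78 °C) promotes intramolecular Friedel–Crafts hydroxyalkylation at C4a to the chroman-4-ol F3 (both C4 epimers), and a second Dess–Martin oxidation of this benzylic alcohol comes back to the route at 19.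

Step 6 (Mitsunobu etherification). The activated beta-hydroxy imide may eliminate to the conjugated enol ether, or substitution at the hindered, ionisable benzylic carbon may be slow and lose configuration. The fallback runs the etherification on a substrate without the acidifying carbonyl. It sets out from 14: LiBH4 (THF, MeOH, 0 °C) gives (1S,2S)-2-(tert-butyldimethylsilyloxy)-1-[4-methoxy-3-(3-methylbut-2-en-1-yl)phenyl]propane-1,3-diol F4. Pivaloyl chloride in pyridine acylates the primary hydroxyl selectively to the pivalate F5. PPh3/DIAD with phenol 5 then gives the inverted (2S,3R) aryl ether pivalate F6. i-Bu2AlH (CH2Cl2, −78 °C) removes the pivalate to give the primary alcohol F1. Dess–Martin oxidation to the aldehyde F2 and Pinnick oxidation (NaClO2, NaH2PO4, 2-methylbut-2-ene, t-BuOH/H2O) come back to the route at 17. Any epimer at the benzylic carbon is a diastereomer and can be removed by chromatography, so the enantiomeric purity rests on the aldol alone.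

Step 2 (C-prenylation). O-alkylation, para C-alkylation between the two MOM ethers and double alkylation may compete with the wanted ortho attack. The fallback alkylates oxygen on purpose and moves the group to carbon by a sigmatropic shift. It sets out from 2: Pd(PPh3)4-catalysed allylic etherification with methyl 2-methylbut-3-en-2-yl carbonate (THF, rt) gives the tertiary allyl ether 1,3-bis(methoxymethoxy)-5-[(2-methylbut-3-en-2-yl)oxy]benzene F7. Heating in toluene (110 °C) brings about the aromatic Claisen rearrangement to one of the two equivalent ortho carbons with allylic transposition, which turns the 1,1-dimethylallyl group into the prenyl group and comes back to the route at 5.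

**Further compounds**

F1 | step 8 | (2S,3R)-3-[3,5-bis(methoxymethoxy)-2-(3-methylbut-2-en-1-yl)phenoxy]-2-(tert-butyldimethylsilyloxy)-3-[4-methoxy-3-(3-methylbut-2-en-1-yl)phenyl]propan-1-ol | COc1ccc([C@@H](Oc2cc(OCOC)cc(OCOC)c2CC=C(C)C)[C@@H](O[Si](C)(C)C(C)(C)C)CO)cc1CC=C(C)C
F2 | step 8 | (2R,3R)-3-[3,5-bis(methoxymethoxy)-2-(3-methylbut-2-en-1-yl)phenoxy]-2-(tert-butyldimethylsilyloxy)-3-[4-methoxy-3-(3-methylbut-2-en-1-yl)phenyl]propanal | COc1ccc([C@@H](Oc2cc(OCOC)cc(OCOC)c2CC=C(C)C)[C@@H](O[Si](C)(C)C(C)(C)C)C=O)cc1CC=C(C)C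
F3 | step 8 | (2R,3S,4RS)-3-(tert-butyldimethylsilyloxy)-5,7-bis(methoxymethoxy)-2-[4-methoxy-3-(3-methylbut-2-en-1-yl)phenyl]-8-(3-methylbut-2-en-1-yl)chroman-4-ol (same spatial arrangement at C2 and C3 as in 19) | COc1ccc([C@H]2Oc3c(CC=C(C)C)c(OCOC)cc(OCOC)c3C(O)[C@@H]2O[Si](C)(C)C(C)(C)C)cc1CC=C(C)C
F4 | step 6 | (1S,2S)-2-(tert-butyldimethylsilyloxy)-1-[4-methoxy-3-(3-methylbut-2-en-1-yl)phenyl]propane-1,3-diol | COc1ccc([C@H](O)[C@@H](O[Si](C)(C)C(C)(C)C)CO)cc1CC=C(C)C
F5 | step 6 | (2S,3S)-2-(tert-butyldimethylsilyloxy)-3-hydroxy-3-[4-methoxy-3-(3-methylbut-2-en-1-yl)phenyl]propyl 2,2-dimethylpropanoate | COc1ccc([C@H](O)[C@@H](O[Si](C)(C)C(C)(C)C)COC(=O)C(C)(C)C)cc1CC=C(C)C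
F6 | step 6 | (2S,3R)-3-[3,5-bis(methoxymethoxy)-2-(3-methylbut-2-en-1-yl)phenoxy]-2-(tert-butyldimethylsilyloxy)-3-[4-methoxy-3-(3-methylbut-2-en-1-yl)phenyl]propyl 2,2-dimethylpropanoate | COc1ccc([C@@H](Oc2cc(OCOC)cc(OCOC)c2CC=C(C)C)[C@@H](O[Si](C)(C)C(C)(C)C)COC(=O)C(C)(C)C)cc1CC=C(C)C
F7 | step 2 | 1,3-bis(methoxymethoxy)-5-[(2-methylbut-3-en-2-yl)oxy]benzene | COCOc1cc(OCOC)cc(OC(C)(C)C=C)c1
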